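The target is a symmetric diarylmethane: two gigantol units joined through one CH2 that sits on C4 of each 3‑methoxy‑5‑alkylphenol ring (ring B), para to the C1 hydroxyl and ortho to the C3 methoxy. The route rests on cutting one aryl C4–CH2 bond. In a biomimetic, acid‑catalysed condensation with formaldehyde, gigantol is hydroxymethylated at this most nucleophilic carbon, the resulting p‑hydroxybenzyl alcohol ionises to a p‑quinone methide, and a second gigantol adds through the same carbon, so the whole skeleton arises in one operation. The precursor is simply unprotected gigantol, made in two steps by Heck coupling and hydrogenation.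

Key step: step 3

Remark: the target has no stereocentre and no other stereogenic element (the diarylmethane rotates freely), so it is a single achiral compound and no stereocontrol is required.

Step 1
Reactants: 1 3‑bromo‑5‑methoxyphenol; 2 2‑methoxy‑4‑vinylphenol (4‑vinylguaiacol)
Product: 3 (E)‑4‑[2‑(3‑hydroxy‑5‑methoxyphenyl)ethenyl]‑2‑methoxyphenol
Conditions: Pd(OAc)2 (3 mol %), P(o‑tol)3 (6 mol %), Et3N (3 equiv), BHT (cat.), DMF, 100 °C, N2
Reagents that add atoms: none
Why: Mizoroki–Heck reaction: Pd(0) inserts into the C–Br bond of 1 (both oxygen substituents are meta to bromine and do not retard it), the terminal alkene carbon of 2 is arylated by syn‑insertion, and syn‑β‑hydride elimination should give the (E)‑stilbene, with free phenols tolerated under amine‑base conditions and BHT suppressing radical polymerisation of 2.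

Step 2
Reactants: 3 (E)‑4‑[2‑(3‑hydroxy‑5‑methoxyphenyl)ethenyl]‑2‑methoxyphenol
Product: 4 gigantol
Conditions: H2 (1 atm), 10 % Pd/C, EtOAc–EtOH, rt
Reagents that add atoms: none
Why: Heterogeneous catalytic hydrogenation saturates the stilbene C=C; no hydrogenolysable group is present (phenolic and methyl‑ether aryl C–O bonds are inert here) and the alkene geometry becomes irrelevant.

Step 3
Reactants: 4 gigantol (two molecules per formaldehyde, used in slight excess)
Product: 7 methylene‑bridged gigantol dimer (target), via C4‑hydroxymethylgigantol 5 (not isolated), via gigantol p‑quinone methide 6 (not isolated)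
Conditions: 37 % aq. CH2O (0.45 equiv, slow addition), HCl (cat.), MeOH–H2O, concentrated in 4, 25→40 °C; unreacted 4 recovered
Reagents that add atoms: formaldehyde, C=O
Why: Acid‑catalysed hydroxymethylation of ring B of 4 at C4 (para to the C1 hydroxyl) gives the p‑hydroxybenzyl alcohol 5, which loses water to the p‑quinone methide 6 (in acid its O‑protonated form, a benzylic cation stabilised by the para OH and ortho OMe); C4 of a second molecule of 4 then adds to the exocyclic CH2 in a Friedel–Crafts‑type 1,6‑addition, and rearomatisation gives 7. The closest known reaction type is the phenol–formaldehyde (Lederer–Manasse/novolac) condensation used to make methylene‑bridged resorcinol‑ and phloroglucinol‑type dimers, and it mirrors the presumed biogenesis from two bibenzyls and a C1 unit. No ring is closed and no stereocentre is formed. The step needs (i) chemoselectivity for ring B over the guaiacyl ring A, secured because only in the meta‑dioxygenated ring B do both oxygens activate the same carbons, (ii) regioselectivity for C4 over C2 and C6 in both C–C bond formations, expected from the para‑directing free hydroxyl reinforced by the ortho methoxy and the flanking alkyl group, and (iii) arrest at the dimer, secured by keeping formaldehyde limiting and adding it slowly to concentrated 4 so that 6 is always intercepted by monomer. Because both bond formations obey the same preference, the symmetric product should be the major isomer.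

Compound list
1 | 3‑bromo‑5‑methoxyphenol | COc1cc(O)cc(Br)c1 | starting material
2 | 2‑methoxy‑4‑vinylphenol | C=Cc1ccc(O)c(OC)c1 | starting material
3 | (E)‑4‑[2‑(3‑hydroxy‑5‑methoxyphenyl)ethenyl]‑2‑methoxyphenol | COc1cc(/C=C/c2cc(O)cc(OC)c2)ccc1O | intermediate
4 | gigantol, 4‑[2‑(3‑hydroxy‑5‑methoxyphenyl)ethyl]‑2‑methoxyphenol | COc1cc(CCc2cc(O)cc(OC)c2)ccc1O | intermediate
5 | 3‑[2‑(4‑hydroxy‑3‑methoxyphenyl)ethyl]‑4‑(hydroxymethyl)‑5‑methoxyphenol | COc1cc(CCc2cc(O)cc(OC)c2CO)ccc1O | intermediate (not isolated)
6 | 3‑[2‑(4‑hydroxy‑3‑methoxyphenyl)ethyl]‑5‑methoxy‑4‑methylidenecyclohexa‑2,5‑dien‑1‑one (p‑quinone methide) | C=C1C(OC)=CC(=O)C=C1CCc1ccc(O)c(OC)c1 | intermediate (not isolated)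
7 | 4,4'‑methylenebis{3‑[2‑(4‑hydroxy‑3‑methoxyphenyl)ethyl]‑5‑methoxyphenol} (CNP0079383.0) | COc1cc(CCc2cc(O)cc(OC)c2Cc2c(CCc3ccc(O)c(OC)c3)cc(O)cc2OC)ccc1O | target

Total step count: 3
Longest linear sequence: 3 steps (1 + 2 → 3 → 4 → 7)

Steps most likely to fail

Step 3 (key step). Several processes may go wrong:
- Regiocontrol may be lost in either electrophilic substitution, through attack at the ring‑B carbons ortho to the hydroxyl or at the guaiacyl ring.
- The quinone methide may be captured intramolecularly by ring A, closing a seven‑membered ring.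
- Condensation may run on to methylene‑bridged oligomers.

The fallback sets out from gigantol 4 and comes back to the route at target 7. It reverses the polarity and fixes the regiochemistry at the monomer stage. Para‑selective monobromination of the ring‑B phenol of 4 with tetrabutylammonium tribromide (CH2Cl2–MeOH, rt) should give 4‑bromo‑3‑[2‑(4‑hydroxy‑3‑methoxyphenyl)ethyl]‑5‑methoxyphenol F1, which can be purified and its substitution pattern checked before any fragments are joined. Benzylation of both phenols (BnBr, K2CO3, DMF) should give 5‑benzyloxy‑1‑[2‑(4‑benzyloxy‑3‑methoxyphenyl)ethyl]‑2‑bromo‑3‑methoxybenzene F2. Bromine–lithium exchange (n‑BuLi, THF, −78 °C) gives the corresponding aryllithium F3. Ethyl formate (0.5 equiv) converts half of it into 4‑benzyloxy‑2‑[2‑(4‑benzyloxy‑3‑methoxyphenyl)ethyl]‑6‑methoxybenzaldehyde F4 (not isolated), to which the other half adds; a water quench should give the symmetric tetrabenzyl diarylmethanol F5, with the bridging carbon bonded to C4 of both rings by construction. Hydrogenolysis (H2, Pd/C, EtOAc–AcOH, rt) then removes the four benzyl ethers and the doubly benzylic, electron‑rich carbinol hydroxyl to give 7.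

Step 1. Several processes may go wrong:
- The electron‑rich vinylphenol may polymerise thermally or by a radical path at 100 °C.
- Phenoxide coordination may deactivate the catalyst.
- Competing α‑arylation may give the 1,1‑diarylethene.

The fallback sets out from 2 (with 1 as the coupling partner) and comes back at gigantol 4, bypassing 3 and step 2. Acetylation of 2 (Ac2O, pyridine, CH2Cl2) gives 4‑acetoxy‑3‑methoxystyrene F6. Anti‑Markovnikov hydroboration with 9‑BBN (THF, 0 °C → rt) gives B‑[2‑(4‑acetoxy‑3‑methoxyphenyl)ethyl]‑9‑borabicyclo[3.3.1]nonane F7 (not isolated). B‑alkyl Suzuki–Miyaura coupling with 1 (Pd(dppf)Cl2, aq. NaOH in excess, THF, 65 °C), with saponification of the aryl acetate by the aqueous base in the same pot, should give 4 directly after acidic work‑up.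

Step 2. The heterogeneous catalyst may be poisoned by phosphine, amine or palladium residues carried over from step 1, leaving the reduction incomplete. The fallback sets out from 3 and comes back at 4: a metal‑free diimide transfer reduction (p‑toluenesulfonyl hydrazide, NaOAc, THF–H2O, reflux) saturates the stilbene by concerted syn delivery of two hydrogens and creates no new compound.

Further compounds
F1 | step 3 | 4‑bromo‑3‑[2‑(4‑hydroxy‑3‑methoxyphenyl)ethyl]‑5‑methoxyphenol | COc1cc(CCc2cc(O)cc(OC)c2Br)ccc1O
F2 | step 3 | 5‑benzyloxy‑1‑[2‑(4‑benzyloxy‑3‑methoxyphenyl)ethyl]‑2‑bromo‑3‑methoxybenzene | COc1cc(CCc2cc(OCc3ccccc3)cc(OC)c2Br)ccc1OCc1ccccc1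
F3 | step 3 | {4‑benzyloxy‑2‑[2‑(4‑benzyloxy‑3‑methoxyphenyl)ethyl]‑6‑methoxyphenyl}lithium | COc1cc(CCc2cc(OCc3ccccc3)cc(OC)c2[Li])ccc1OCc1ccccc1
F4 | step 3 | 4‑benzyloxy‑2‑[2‑(4‑benzyloxy‑3‑methoxyphenyl)ethyl]‑6‑methoxybenzaldehyde | COc1cc(CCc2cc(OCc3ccccc3)cc(OC)c2C=O)ccc1OCc1ccccc1
F5 | step 3 | bis{4‑benzyloxy‑2‑[2‑(4‑benzyloxy‑3‑methoxyphenyl)ethyl]‑6‑methoxyphenyl}methanol | COc1cc(CCc2cc(OCc3ccccc3)cc(OC)c2C(O)c2c(CCc3ccc(OCc4ccccc4)c(OC)c3)cc(OCc3ccccc3)cc2OC)ccc1OCc1ccccc1
F6 | step 1 | 4‑acetoxy‑3‑methoxystyrene | C=Cc1ccc(OC(C)=O)c(OC)c1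
F7 | step 1 | B‑[2‑(4‑acetoxy‑3‑methoxyphenyl)ethyl]‑9‑borabicyclo[3.3.1]nonane | CC(=O)Oc1ccc(CCB2C3CCCC2CCC3)cc1OC
F0 | step 2 | none | none
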